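**Retrosynthetic overview**
- Target ⇐ one hydrogenation (exocyclic C=CH2 → CH–CH3, O-benzyl removed) ⇐ Wittig methylenation ⇐ α-quaternary ketone carrying the benzoxazolylmethyl group.
- That ketone ⇐ regiospecific enolate (unmasked from a silyl enol ether) + 7-(bromomethyl)benzoxazole; the quaternary C–C bond is made on the convex face of a cis-fused bicycle.
- Silyl enol ether with the ring olefin ⇐ enol triflate/methyl coupling ⇐ cis-fused bicyclic keto silyl enol ether.
- Key step: that bicycle ⇐ acyclic (E)-trienone (isopropenyl ketone + 2-silyloxy diene) by a catalytic enantioselective intramolecular Diels–Alder reaction that closes rings A and B together and sets both ring-fusion stereocentres.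
- Ring order: oxazole ring in the aryl branch (from isovanillin); carbocyclic rings A and B in one operation in the terpenoid branch (from δ-valerolactone, a C4 keto-ylide and isopropenylmagnesium bromide); no ring is formed after fragment union.

The enantiomer of the acid catalyst of step 5 is chosen to give the (4aS,8aR) adduct; the sense is checked in the first run.
Locants C-1, C-2, C-4a, C-5, C-8a in the "Why" lines are those of the octahydronaphthalene unit of the target.

**Route**

Step 1
Reactants: 1 δ-valerolactone (oxan-2-one)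
Product: 2 5-hydroxy-N-methoxy-N-methylpentanamide
Conditions: MeNH(OMe)·HCl, AlMe3, CH2Cl2, 0 °C to rt; dilute HCl work-up
Reagents that add atoms: N,O-dimethylhydroxylamine hydrochloride, CNOC.Cl
Why: Weinreb aminolysis of a lactone by the aluminium amide formed in the flask opens the ring to the hydroxy Weinreb amide without over-reaction; no stereocentre is involved.

Step 2
Reactants: 2 5-hydroxy-N-methoxy-N-methylpentanamide; 3 3-(triphenyl-λ5-phosphanylidene)butan-2-one
Product: 5 (5E)-N-methoxy-N,6-dimethyl-7-oxooct-5-enamide, via aldehyde 4 (not isolated)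
Conditions: TEMPO (2,2,6,6-tetramethylpiperidin-1-oxyl, 10 mol %), PhI(OAc)2, CH2Cl2, rt; then 3, 40 °C
Reagents that add atoms: none
Why: The nitroxyl-catalysed oxidation stops at the aldehyde and the stabilised ylide then gives the trisubstituted enone with E geometry in a one-pot oxidation–Wittig olefination.

Step 3
Reactants: 5 (5E)-N-methoxy-N,6-dimethyl-7-oxooct-5-enamide
Product: 6 (5E)-N-methoxy-N,6-dimethyl-7-[(triisopropylsilyl)oxy]octa-5,7-dienamide
Conditions: i-Pr3SiOTf, Et3N, CH2Cl2, −78 to 0 °C
Reagents that add atoms: triisopropylsilyl trifluoromethanesulfonate, CC(C)[Si](C(C)C)(C(C)C)OS(=O)(=O)C(F)(F)F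
Why: Soft enolisation of the methyl ketone at its α'-methyl group gives the cross-conjugated 2-silyloxy diene (silyl enol ether formation), the Weinreb amide being far less acidic.

Step 4
Reactants: 6 (5E)-N-methoxy-N,6-dimethyl-7-[(triisopropylsilyl)oxy]octa-5,7-dienamide; 7 isopropenylmagnesium bromide
Product: 8 (7E)-2,8-dimethyl-9-[(triisopropylsilyl)oxy]deca-1,7,9-trien-3-one
Conditions: THF, −40 to 0 °C; aq. NH4Cl quench at 0 °C; kept cold and used at once
Reagents that add atoms: none
Why: Weinreb ketone synthesis, in which the chelated tetrahedral adduct prevents a second addition and the silyl dienol ether, which also masks the methyl ketone, is inert to the Grignard reagent.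

Step 5
Reactants: 8 (7E)-2,8-dimethyl-9-[(triisopropylsilyl)oxy]deca-1,7,9-trien-3-one
Product: 9 (4aS,8aR)-5,8a-dimethyl-6-[(triisopropylsilyl)oxy]-3,4,4a,7,8,8a-hexahydronaphthalen-1(2H)-one
Conditions: the appropriate enantiomer of 3,3'-bis(2,4,6-triisopropylphenyl)-1,1'-binaphthalene-2,2'-diyl N-triflylphosphoramidate, (ArO)2P(O)NHSO2CF3 (5 mol %), 4 Å molecular sieves, toluene (0.02 M), −78 to −40 °C
Reagents that add atoms: none
Why: Proposed new method: the strong chiral Brønsted acid hydrogen-bonds/protonates the isopropenyl ketone and lowers its LUMO, so the electron-rich 2-silyloxy diene adds in a concerted, asynchronous intramolecular Diels–Alder reaction that closes rings A and B at once; the tether carbonyl sits endo, which places the angular methyl and the ring-fusion hydrogen cis, and the chiral phosphoramidate counter-ion shields one face of the ion-paired enone so that both ring-fusion stereocentres are set together; the closest known reaction types are the N-triflylphosphoramide-catalysed enantioselective Diels–Alder reaction of ethyl vinyl ketone with 2-silyloxy dienes and the cis-selective intramolecular Diels–Alder reaction of 1,7,9-decatrien-3-ones.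

Step 6
Reactants: 9 (4aS,8aR)-5,8a-dimethyl-6-[(triisopropylsilyl)oxy]-3,4,4a,7,8,8a-hexahydronaphthalen-1(2H)-one
Product: 11 (4aS,8aR)-5,8a-dimethyl-6-[(triisopropylsilyl)oxy]-3,4,4a,7,8,8a-hexahydronaphthalen-1-yl trifluoromethanesulfonate, via potassium enolate 10 (not isolated)
Conditions: KN(SiMe3)2, THF, −78 °C; then PhNTf2, −78 to 0 °C
Reagents that add atoms: N-phenylbis(trifluoromethanesulfonimide), O=S(=O)(N(c1ccccc1)S(=O)(=O)C(F)(F)F)C(F)(F)F
Why: The ketone can enolise only toward its CH2 group because the other α-carbon is quaternary, so enol triflate formation gives a single regioisomer and leaves the silyl enol ether and both stereocentres untouched.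

Step 7
Reactants: 11 (4aS,8aR)-5,8a-dimethyl-6-[(triisopropylsilyl)oxy]-3,4,4a,7,8,8a-hexahydronaphthalen-1-yl trifluoromethanesulfonate
Product: 12 triisopropyl{[(4aR,8aR)-1,4a,5-trimethyl-3,4,4a,7,8,8a-hexahydronaphthalen-2-yl]oxy}silane
Conditions: MeMgBr, Fe(acac)3 (5 mol %), THF/NMP, −30 to 0 °C
Reagents that add atoms: methylmagnesium bromide, C[Mg]Br
Why: Iron-catalysed Kumada-type cross-coupling of the alkenyl triflate with the methyl Grignard reagent fixes the trisubstituted ring olefin exactly where the triflate stood, and the silyl enol ether tolerates the conditions.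

Step 8
Reactants: 13 isovanillin (3-hydroxy-4-methoxybenzaldehyde)
Product: 15 4-methoxybenzene-1,3-diol, via aryl formate 14 (not isolated)
Conditions: 30 % H2O2, H2SO4 (cat.), MeOH, rt
Reagents that add atoms: hydrogen peroxide, OO
Why: Acid-catalysed Dakin-type (Baeyer–Villiger) oxidation, in which the para-methoxy group drives aryl migration and the formate is methanolysed in the same pot.

Step 9
Reactants: 15 4-methoxybenzene-1,3-diol
Product: 16 4-methoxy-6-nitrosobenzene-1,3-diol
Conditions: NaNO2, AcOH/H2O, 0 °C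
Reagents that add atoms: sodium nitrite, [Na+].[O-]N=O
Why: Electrophilic C-nitrosation of the resorcinol unit occurs at the position para to one hydroxyl and ortho to the other, which is less hindered than the site between the two hydroxyls, and avoids the oxidising conditions of nitration.

Step 10
Reactants: 16 4-methoxy-6-nitrosobenzene-1,3-diol
Product: 18 5-methoxy-2-methyl-1,3-benzoxazol-6-ol, via aminophenol 17 (not isolated)
Conditions: H2 (1 atm), Pd/C, THF, rt; then CH3C(OEt)3, TsOH (5 mol %), 65 °C
Reagents that add atoms: triethyl orthoacetate, CCOC(C)(OCC)OCC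
Why: Hydrogenation gives the air-sensitive o-aminophenol, which is condensed at once with the orthoester to close the oxazole ring (benzoxazole synthesis); only the hydroxyl ortho to nitrogen can cyclise.

Step 11
Reactants: 18 5-methoxy-2-methyl-1,3-benzoxazol-6-ol
Product: 19 7-(hydroxymethyl)-5-methoxy-2-methyl-1,3-benzoxazol-6-ol
Conditions: 37 % aq. HCHO, NaOH (1 equiv), H2O/THF, 0 °C to rt
Reagents that add atoms: formaldehyde, C=O
Why: Lederer–Manasse hydroxymethylation of the phenoxide, which has a single free ortho position and a ring-fused para position, so only C-7 can react.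

Step 12
Reactants: 19 7-(hydroxymethyl)-5-methoxy-2-methyl-1,3-benzoxazol-6-ol
Product: 20 [6-(benzyloxy)-5-methoxy-2-methyl-1,3-benzoxazol-7-yl]methanol
Conditions: BnBr (1.05 equiv), K2CO3, acetone, 50 °C
Reagents that add atoms: benzyl bromide, BrCc1ccccc1
Why: Williamson etherification, in which carbonate deprotonates only the phenol and leaves the benzylic alcohol untouched.

Step 13
Reactants: 20 [6-(benzyloxy)-5-methoxy-2-methyl-1,3-benzoxazol-7-yl]methanol
Product: 21 6-(benzyloxy)-7-(bromomethyl)-5-methoxy-2-methyl-1,3-benzoxazole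
Conditions: CBr4, PPh3, CH2Cl2, 0 °C; used crude
Reagents that add atoms: carbon tetrabromide, BrC(Br)(Br)Br
Why: Appel bromination converts the electron-rich benzylic alcohol to the bromide under neutral conditions that do not protonate or open the benzoxazole.

Step 14
Reactants: 12 triisopropyl{[(4aR,8aR)-1,4a,5-trimethyl-3,4,4a,7,8,8a-hexahydronaphthalen-2-yl]oxy}silane; 21 6-(benzyloxy)-7-(bromomethyl)-5-methoxy-2-methyl-1,3-benzoxazole
Product: 23 (1S,4aR,8aR)-1-{[6-(benzyloxy)-5-methoxy-2-methyl-1,3-benzoxazol-7-yl]methyl}-1,4a,5-trimethyl-3,4,4a,7,8,8a-hexahydronaphthalen-2(1H)-one, via sulfonium enolate 22 (not isolated)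
Conditions: [(Me2N)3S][Me3SiF2] (TASF, 1.1 equiv), THF, 0 °C; then 21, −40 °C to rt
Reagents that add atoms: none
Why: Fluoride cleaves the Si–O bond to give the regiodefined tetrasubstituted enolate, which is C-benzylated (fluoride-promoted alkylation of a silyl enol ether) on the convex face of the cis-fused bicycle, away from ring A, so the new quaternary C-1 carries CH2Ar cis to H-8a and to the angular methyl.

Step 15
Reactants: 23 (1S,4aR,8aR)-1-{[6-(benzyloxy)-5-methoxy-2-methyl-1,3-benzoxazol-7-yl]methyl}-1,4a,5-trimethyl-3,4,4a,7,8,8a-hexahydronaphthalen-2(1H)-one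
Product: 24 6-(benzyloxy)-5-methoxy-2-methyl-7-{[(1S,4aR,8aS)-1,4a,5-trimethyl-2-methylidene-1,2,3,4,4a,7,8,8a-octahydronaphthalen-1-yl]methyl}-1,3-benzoxazole
Conditions: Ph3PCH3Br (3 equiv), KOtBu (2.8 equiv), toluene, 90 °C
Reagents that add atoms: methyltriphenylphosphonium bromide, C[P+](c1ccccc1)(c1ccccc1)c1ccccc1.[Br-]
Why: Wittig methylenation with excess ylide at high temperature is the standard answer to a ketone flanked by a quaternary carbon, and no epimerisable stereocentre is adjacent.

Step 16
Reactants: 24 6-(benzyloxy)-5-methoxy-2-methyl-7-{[(1S,4aR,8aS)-1,4a,5-trimethyl-2-methylidene-1,2,3,4,4a,7,8,8a-octahydronaphthalen-1-yl]methyl}-1,3-benzoxazole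
Product: 26 5-methoxy-2-methyl-7-{[(1R,2S,4aR,8aS)-1,2,4a,5-tetramethyl-1,2,3,4,4a,7,8,8a-octahydronaphthalen-1-yl]methyl}-1,3-benzoxazol-6-ol (target), via benzyl ether 25 (not isolated)
Conditions: H2 (1 atm), Pd/C (5 %), EtOAc, rt; stopped after two equivalents of H2
Reagents that add atoms: none
Why: Heterogeneous hydrogenation adds H2 to the exocyclic 1,1-disubstituted alkene from the convex face, opposite the axial C-1 methyl and ring A, so the C-2 methyl ends cis to the C-1 methyl, and the same catalyst hydrogenolyses the benzyl ether while the hindered trisubstituted ring olefin reacts far more slowly.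

**Compound list**
1 | δ-valerolactone (oxan-2-one) | O=C1CCCCO1 | starting material
2 | 5-hydroxy-N-methoxy-N-methylpentanamide | CON(C)C(=O)CCCCO | intermediate
3 | 3-(triphenyl-λ5-phosphanylidene)butan-2-one | CC(=O)C(C)=P(c1ccccc1)(c1ccccc1)c1ccccc1 | starting material
4 | N-methoxy-N-methyl-5-oxopentanamide | CON(C)C(=O)CCCC=O | intermediate
5 | (5E)-N-methoxy-N,6-dimethyl-7-oxooct-5-enamide | CC(=O)/C(C)=C/CCCC(=O)N(C)OC | intermediate
6 | (5E)-N-methoxy-N,6-dimethyl-7-[(triisopropylsilyl)oxy]octa-5,7-dienamide | C=C(O[Si](C(C)C)(C(C)C)C(C)C)/C(C)=C/CCCC(=O)N(C)OC | intermediate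
7 | isopropenylmagnesium bromide | C=C(C)[Mg]Br | starting material
8 | (7E)-2,8-dimethyl-9-[(triisopropylsilyl)oxy]deca-1,7,9-trien-3-one | C=C(C)C(=O)CCC/C=C(C)/C(=C)O[Si](C(C)C)(C(C)C)C(C)C | intermediate
9 | (4aS,8aR)-5,8a-dimethyl-6-[(triisopropylsilyl)oxy]-3,4,4a,7,8,8a-hexahydronaphthalen-1(2H)-one (cis-fused) | CC1=C(O[Si](C(C)C)(C(C)C)C(C)C)CC[C@@]2(C)C(=O)CCC[C@@H]12 | intermediate
10 | potassium (4aS,8aR)-5,8a-dimethyl-6-[(triisopropylsilyl)oxy]-3,4,4a,7,8,8a-hexahydronaphthalen-1-olate | CC1=C(O[Si](C(C)C)(C(C)C)C(C)C)CC[C@@]2(C)C([O-])=CCC[C@@H]12.[K+] | intermediate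
11 | (4aS,8aR)-5,8a-dimethyl-6-[(triisopropylsilyl)oxy]-3,4,4a,7,8,8a-hexahydronaphthalen-1-yl trifluoromethanesulfonate | CC1=C(O[Si](C(C)C)(C(C)C)C(C)C)CC[C@@]2(C)C(OS(=O)(=O)C(F)(F)F)=CCC[C@@H]12 | intermediate
12 | triisopropyl{[(4aR,8aR)-1,4a,5-trimethyl-3,4,4a,7,8,8a-hexahydronaphthalen-2-yl]oxy}silane | CC1=C(O[Si](C(C)C)(C(C)C)C(C)C)CC[C@@]2(C)C(C)=CCC[C@@H]12 | intermediate
13 | isovanillin (3-hydroxy-4-methoxybenzaldehyde) | COc1ccc(C=O)cc1O | starting material
14 | 3-hydroxy-4-methoxyphenyl formate | COc1ccc(OC=O)cc1O | intermediate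
15 | 4-methoxybenzene-1,3-diol | COc1ccc(O)cc1O | intermediate
16 | 4-methoxy-6-nitrosobenzene-1,3-diol | COc1cc(N=O)c(O)cc1O | intermediate
17 | 4-amino-6-methoxybenzene-1,3-diol | COc1cc(N)c(O)cc1O | intermediate
18 | 5-methoxy-2-methyl-1,3-benzoxazol-6-ol | COc1cc2nc(C)oc2cc1O | intermediate
19 | 7-(hydroxymethyl)-5-methoxy-2-methyl-1,3-benzoxazol-6-ol | COc1cc2nc(C)oc2c(CO)c1O | intermediate
20 | [6-(benzyloxy)-5-methoxy-2-methyl-1,3-benzoxazol-7-yl]methanol | COc1cc2nc(C)oc2c(CO)c1OCc1ccccc1 | intermediate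
21 | 6-(benzyloxy)-7-(bromomethyl)-5-methoxy-2-methyl-1,3-benzoxazole | COc1cc2nc(C)oc2c(CBr)c1OCc1ccccc1 | intermediate
22 | tris(dimethylamino)sulfonium (4aR,8aR)-1,4a,5-trimethyl-3,4,4a,7,8,8a-hexahydronaphthalen-2-olate | CC1=C([O-])CC[C@@]2(C)C(C)=CCC[C@@H]12.CN(C)[S+](N(C)C)N(C)C | intermediate
23 | (1S,4aR,8aR)-1-{[6-(benzyloxy)-5-methoxy-2-methyl-1,3-benzoxazol-7-yl]methyl}-1,4a,5-trimethyl-3,4,4a,7,8,8a-hexahydronaphthalen-2(1H)-one | COc1cc2nc(C)oc2c(C[C@]2(C)C(=O)CC[C@@]3(C)C(C)=CCC[C@@H]23)c1OCc1ccccc1 | intermediate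
24 | 6-(benzyloxy)-5-methoxy-2-methyl-7-{[(1S,4aR,8aS)-1,4a,5-trimethyl-2-methylidene-1,2,3,4,4a,7,8,8a-octahydronaphthalen-1-yl]methyl}-1,3-benzoxazole | COc1cc2nc(C)oc2c(C[C@]2(C)C(=C)CC[C@@]3(C)C(C)=CCC[C@@H]23)c1OCc1ccccc1 | intermediate
25 | 6-(benzyloxy)-5-methoxy-2-methyl-7-{[(1R,2S,4aR,8aS)-1,2,4a,5-tetramethyl-1,2,3,4,4a,7,8,8a-octahydronaphthalen-1-yl]methyl}-1,3-benzoxazole | COc1cc2nc(C)oc2c(C[C@]2(C)[C@@H](C)CC[C@@]3(C)C(C)=CCC[C@@H]23)c1OCc1ccccc1 | intermediate
26 | 5-methoxy-2-methyl-7-{[(1R,2S,4aR,8aS)-1,2,4a,5-tetramethyl-1,2,3,4,4a,7,8,8a-octahydronaphthalen-1-yl]methyl}-1,3-benzoxazol-6-ol | COc1cc2nc(C)oc2c(C[C@]2(C)[C@@H](C)CC[C@@]3(C)C(C)=CCC[C@@H]23)c1O | target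

**Step count and risks**
Total step count: 16.
Longest linear sequence: 10 steps (steps 1–7, then 14–16); the aryl branch is 6 steps (8–13) before the union.

The three steps most likely to fail:

Step 5 (key cycloaddition). The risks are low enantioselectivity with an α-methyl vinyl ketone that has no precedent with this catalyst class, protodesilylation of the diene, racemic thermal background, and some trans-fused adduct. The fallback sets out from 8 and keeps the two-ring closure but switches from acid activation of the dienophile to amine activation of the diene. The silyl group of 8 is removed with HF·pyridine in THF at 0 °C to give (7E)-2,8-dimethyldeca-1,7-diene-3,9-dione F1. F1 is treated with 9-amino-9-deoxy-epi-quinidine or 9-amino-9-deoxy-epi-quinine (20 mol %, the pseudoenantiomer that delivers (4aS,8aR)-F2) and 2-fluorobenzoic acid (40 mol %) in toluene. The methyl enone forms a cross-conjugated dienamine that adds twice to the isopropenyl ketone (Michael/Michael, a formal [4+2]), closing rings A and B together. Hydrolysis gives the cis-fused (4aS,8aR)-5,8a-dimethyl-3,4,4a,7,8,8a-hexahydronaphthalene-1,6(2H,5H)-dione F2, whose methyl-bearing α-carbon is a mixture that does not matter. F2 is silylated under equilibrating conditions at the less hindered ring B ketone, toward its more substituted α-carbon (i-Pr3SiOTf 1.05 equiv, Et3N, CH2Cl2, 0 °C to rt), and the route is rejoined at 9.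

Step 14 (quaternary benzylation). The risks are O-alkylation of the hindered enolate, proton transfer from the acidic 2-methyl group of the benzoxazole, and attack on the wrong face, since the angular methyl also sits on the convex face. The fallback sets out from 12 and 19 and replaces the SN2 alkylation by conjugate addition to an ortho-quinone methide. Tf2NH (5 mol %) in CH2Cl2 at −40 °C ionises the benzylic alcohol of 19 to the quinone methide, which 12 captures in a Mukaiyama–Michael addition. This gives the free phenol (1S,4aR,8aR)-1-[(6-hydroxy-5-methoxy-2-methyl-1,3-benzoxazol-7-yl)methyl]-1,4a,5-trimethyl-3,4,4a,7,8,8a-hexahydronaphthalen-2(1H)-one F3. O-Benzylation of F3 (BnBr, K2CO3, acetone) brings the material back to the route at 23.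

Step 16 (final hydrogenation). The risks are palladium-induced migration of the exocyclic alkene into the ring, partial reduction of the trisubstituted ring olefin, and the wrong C-2 epimer. The fallback sets out from 24 and sets C-2 by hydroboration instead of hydrogenation. 9-BBN (THF, rt) reacts only with the 1,1-disubstituted alkene, from the convex face, and NaOH/H2O2 then gives [(1S,2S,4aR,8aS)-1-{[6-(benzyloxy)-5-methoxy-2-methyl-1,3-benzoxazol-7-yl]methyl}-1,4a,5-trimethyl-1,2,3,4,4a,7,8,8a-octahydronaphthalen-2-yl]methanol F4. Mesylation (MsCl, Et3N, CH2Cl2) gives [(1S,2S,4aR,8aS)-1-{[6-(benzyloxy)-5-methoxy-2-methyl-1,3-benzoxazol-7-yl]methyl}-1,4a,5-trimethyl-1,2,3,4,4a,7,8,8a-octahydronaphthalen-2-yl]methyl methanesulfonate F5. LiEt3BH in THF reduces F5 to the methyl compound, which rejoins the route at 25. Only the benzyl ether of 25 then remains to be hydrogenolysed (H2, Pd/C) to 26.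

**Further compounds**
F1 | step 5 | (7E)-2,8-dimethyldeca-1,7-diene-3,9-dione | C=C(C)C(=O)CCC/C=C(C)/C(C)=O
F2 | step 5 | (4aS,8aR)-5,8a-dimethyl-3,4,4a,7,8,8a-hexahydronaphthalene-1,6(2H,5H)-dione (cis-fused; mixture at C-5) | CC1C(=O)CC[C@@]2(C)C(=O)CCC[C@@H]12
F3 | step 14 | (1S,4aR,8aR)-1-[(6-hydroxy-5-methoxy-2-methyl-1,3-benzoxazol-7-yl)methyl]-1,4a,5-trimethyl-3,4,4a,7,8,8a-hexahydronaphthalen-2(1H)-one | COc1cc2nc(C)oc2c(C[C@]2(C)C(=O)CC[C@@]3(C)C(C)=CCC[C@@H]23)c1O
F4 | step 16 | [(1S,2S,4aR,8aS)-1-{[6-(benzyloxy)-5-methoxy-2-methyl-1,3-benzoxazol-7-yl]methyl}-1,4a,5-trimethyl-1,2,3,4,4a,7,8,8a-octahydronaphthalen-2-yl]methanol | COc1cc2nc(C)oc2c(C[C@]2(C)[C@@H](CO)CC[C@@]3(C)C(C)=CCC[C@@H]23)c1OCc1ccccc1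
F5 | step 16 | [(1S,2S,4aR,8aS)-1-{[6-(benzyloxy)-5-methoxy-2-methyl-1,3-benzoxazol-7-yl]methyl}-1,4a,5-trimethyl-1,2,3,4,4a,7,8,8a-octahydronaphthalen-2-yl]methyl methanesulfonate | COc1cc2nc(C)oc2c(C[C@]2(C)[C@@H](COS(C)(=O)=O)CC[C@@]3(C)C(C)=CCC[C@@H]23)c1OCc1ccccc1
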